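**Retrosynthetic overview**

1. Endgame: the C3–C4 oxirane comes last, by hydroxyl-directed epoxidation of cyclohexenol 29. The free 2α-OH and the C6 isobutyrate come together from one Evans–Tishchenko reduction of a β-hydroxy enone, and the C5 acetate from a Mitsunobu inversion.
2. Key disconnection (C2–C3 and C4–C5): in the carbocycle the two-carbon unit C3–C4(Me) sits between the two oxygen-bearing ring carbons C2 and C5, i.e. a 2-ene-1,4-dioxygenated cyclohexene once the epoxide is read as an alkene. It is therefore inserted as 2-nitropropene (CH2 becomes C3, the nitro-bearing carbon becomes C4) between the C2 nitronate and the C5 aldehyde of acyclic γ-nitroaldehyde 7 in one nitro-Michael/Henry domino. Both nitro groups are traceless: Nef at C2, loss of nitrite from C4 gives the C3=C4 enone.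
3. Compound 7 (C5–C6–C1–C2, with C6 and C1 set) comes from an organocatalytic anti-Michael addition of silyloxyacetaldehyde 6 to nitroalkene 5.
4. Side chain: grown from the acetal stub on C1 by α-methylenation (C1′=CH2), a reagent-controlled boron aldol (C2′), a 1,3-anti reduction (C4′) and double isobutyrylation.
5. Ring order: the cyclohexane ring is the only carbocycle and is closed in step 5; the oxirane is closed in step 17.

Key step: step 5

Remark: ring atoms are numbered C1 (side chain), C2 (OH), C3/C4 (epoxide, Me on C4), C5 (OAc), C6 (O-isobutyryl), side-chain atoms C1′ (=CH2 carbon) to C5′ (CMe2OH), and β is the face of the C1 side chain; in this numbering all eight stereocentres of the target are S. The configurations drawn at the nitro-bearing carbons of 11 and 12 are assumed (they are erased in step 6), and the antipodes of the catalyst in step 3 and of the borane in step 13 are taken to be those that deliver the drawn enantiomers.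

**Step 1**
Reactants: 1 3,3-diethoxypropan-1-ol
Product: 2 3,3-diethoxypropanal
Conditions: (COCl)2, DMSO, CH2Cl2, −78 °C; Et3N, −78 °C → 0 °C
Reagents that add atoms: none
Why: Swern oxidation of a primary alcohol under basic, anhydrous conditions that leave the acid-labile acetal intact; no stereocentre is involved.

**Step 2**
Reactants: 2 3,3-diethoxypropanal; 3 nitromethane
Product: 5 (E)-4,4-diethoxy-1-nitrobut-1-ene, via nitro alcohol 4 (not isolated)
Conditions: MeNO2 (5 equiv), 1,1,3,3-tetramethylguanidine (5 mol %), THF, 0 °C; then MsCl, Et3N, CH2Cl2, −20 °C → 0 °C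
Reagents that add atoms: none
Why: Henry addition followed by mesylation and E1cB elimination should give the conjugated nitroalkene as the thermodynamically preferred (E) isomer.

**Step 3**
Reactants: 5 (E)-4,4-diethoxy-1-nitrobut-1-ene; 6 (tert-butyldimethylsilyloxy)acetaldehyde
Product: 7 (2S,3S)-2-(tert-butyldimethylsilyloxy)-5,5-diethoxy-3-(nitromethyl)pentanal
Conditions: 1-[(1R,2R)-2-aminocyclohexyl]-3-[3,5-bis(trifluoromethyl)phenyl]thiourea (15 mol %), 6 (2 equiv), CH2Cl2, rt
Reagents that add atoms: none
Why: anti-selective enamine Michael addition of an α-silyloxy aldehyde to a nitroalkene under primary amine–thiourea catalysis; the (Z)-enamine, held by an N–H···O hydrogen bond to the silyloxy group, adds to the thiourea-bound nitroalkene and should set C6 and C1 in the 2,3-anti (2S,3S) sense that becomes the cis C1/C6 relationship of the ring.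

**Step 4**
Reactants: 8 2-nitropropan-1-ol
Product: 9 2-nitropropene
Conditions: phthalic anhydride, 150–180 °C, distillation at reduced pressure; used at once
Reagents that add atoms: none
Why: thermal dehydration of a β-nitro alcohol through its phthalate half-ester (elimination), with the volatile nitroalkene distilled out as it forms; no stereocentre.

**Step 5**
Reactants: 7 (2S,3S)-2-(tert-butyldimethylsilyloxy)-5,5-diethoxy-3-(nitromethyl)pentanal; 9 2-nitropropene
Product: 11 dinitrocyclohexanol (C1 β-CH2CH(OEt)2; C2 β-NO2; C4 β-Me and α-NO2; C5 α-OH; C6 β-OTBS), via acyclic dinitro aldehyde 10 (not isolated)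
Conditions: DBU (0.2 equiv), MeCN, −20 °C, slow addition of 9 (1.5 equiv); then 0 °C; AcOH quench
Reagents that add atoms: none
Why: DBU generates the nitronate of the primary nitro group of 7 (C2), which adds to the unsubstituted CH2 terminus of 2-nitropropene to form C2–C3; the new tertiary nitronate carbon (C4, carrying the methyl) then attacks the C5 aldehyde in an intramolecular Henry reaction that forms C4–C5 and closes the carbocycle. The closest known reaction type is the base-mediated nitro-Michael/Henry domino of γ-nitroaldehydes with nitroalkenes used in organocatalytic Michael/Michael/Henry cyclohexane syntheses. The six-membered ring closes in the 6-(enolexo)-exo-trig mode (nitronate carbon onto the aldehyde). C5 is set in a chair transition state with the C6 silyloxy group equatorial and antiperiplanar to the forming bond, which should place the new hydroxyl trans to it (5α-OH), and reversible Henry closure favours the same trans-diequatorial arrangement; C1 and C6 are carried over from 7, and the configurations at the nitro-bearing C2 and C4 are immaterial because both centres are erased in step 6. The step needs chemoselective deprotonation of the nitromethyl group without enolising the α-silyloxy aldehyde and a regioselective union (CH2 to C2, nitronate carbon to C5); the acidity gap between nitroalkane and aldehyde α-C–H, the fixed polarity of 2-nitropropene and the presence of a single aldehyde secure both.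

**Step 6**
Reactants: 11 dinitrocyclohexanol
Product: 13 4-hydroxy enone (C2 ketone; C3=C4 with Me on C4; 5α-OH; 6β-OTBS; C1 β-CH2CH(OEt)2), via nitro ketone 12 (not isolated)
Conditions: NaNO2, AcOH, DMSO, 35 °C; then Et3N, CH2Cl2, 0 °C
Reagents that add atoms: none
Why: a nitrite-mediated Nef reaction converts only the secondary nitro group at C2 into the ketone (the tertiary C4 nitro group cannot form a nitronate, and the non-basic medium prevents retro-Henry opening), after which Et3N expels nitrite from the β-nitro ketone by E1cB elimination to give the C3=C4 enone without touching C1, C5 or C6.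

**Step 7**
Reactants: 13 4-hydroxy enone
Product: 14 5β-acetoxy enone (6β-OTBS)
Conditions: PPh3, DIAD, AcOH, toluene, 0 °C → rt
Reagents that add atoms: acetic acid CC(=O)O
Why: Mitsunobu esterification, in which SN2 displacement of the oxyphosphonium group by acetate inverts C5 and so turns the 5α-alcohol into the 5β-acetate, cis to the C6 oxygen as in the target.

**Step 8**
Reactants: 14 5β-acetoxy enone
Product: 15 6β-hydroxy-5β-acetoxy enone
Conditions: HF·pyridine, pyridine, THF, 0 °C → rt
Reagents that add atoms: none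
Why: fluoride cleavage of the secondary silyl ether under pyridine-buffered conditions that should spare the acetal, the allylic acetate and the β-hydroxy enone that is formed.

**Step 9**
Reactants: 15 6β-hydroxy-5β-acetoxy enone
Product: 17 cyclohexenol (2α-OH; C3=C4; 5β-OAc; 6β-O-isobutyryl; C1 β-CH2CH(OEt)2), via hemiacetal 16 (not isolated)
Conditions: i-PrCHO (8 equiv), SmI2 (0.3 equiv, premixed with the aldehyde to give the trivalent samarium catalyst), THF, −10 °C
Reagents that add atoms: isobutyraldehyde CC(C)C=O
Why: Evans–Tishchenko reduction, in which the samarium-bound hemiacetal formed from the C6 hydroxyl and isobutyraldehyde delivers its hydride intramolecularly to the β face of the C2 carbonyl through a six-membered transition state; this should give the 1,3-anti product, i.e. the 2α-alcohol (C2 R), and leaves the C6 oxygen as its isobutyrate in the same operation.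

**Step 10**
Reactants: 17 cyclohexenol
Product: 19 aldehyde (C1 β-CH2CHO; 2α-OTES; 5β-OAc; 6β-O-isobutyryl), via collidinium salt 18 (not isolated)
Conditions: TESOTf (3 equiv), 2,4,6-collidine (4.5 equiv), CH2Cl2, 0 °C; then H2O
Reagents that add atoms: triethylsilyl trifluoromethanesulfonate CC[Si](CC)(CC)OS(=O)(=O)C(F)(F)F; water O
Why: silyl triflate/collidine chemistry, in which the triflate silylates the C2 hydroxyl and converts the diethyl acetal via its oxocarbenium ion into a collidinium salt that water hydrolyses to the aldehyde under non-acidic conditions; no stereocentre is touched and the esters are inert.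

**Step 11**
Reactants: 19 aldehyde
Product: 21 enal (C1 β-C(=CH2)CHO; 2α-OTES; 5β-OAc; 6β-O-isobutyryl), via Mannich base 20 (not isolated)
Conditions: CH2=NMe2+ I− (Eschenmoser's salt), Et3N, CH2Cl2, rt
Reagents that add atoms: dimethyl(methylidene)ammonium iodide C=[N+](C)C.[I-]
Why: Mannich reaction of the aldehyde followed by E1cB loss of dimethylamine installs the exocyclic methylene on C1′; no new stereocentre is formed, and C1 is no longer α to a ring carbonyl, so it cannot epimerise.

**Step 12**
Reactants: 22 3-hydroxy-3-methylbutan-2-one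
Product: 23 3-methyl-3-(triethylsilyloxy)butan-2-one
Conditions: TESOTf, 2,6-lutidine, CH2Cl2, 0 °C
Reagents that add atoms: triethylsilyl trifluoromethanesulfonate CC[Si](CC)(CC)OS(=O)(=O)C(F)(F)F
Why: silylation of a tertiary alcohol with a silyl triflate; no stereocentre.

**Step 13**
Reactants: 23 3-methyl-3-(triethylsilyloxy)butan-2-one; 21 enal
Product: 26 (2′S)-β-hydroxy ketone, via enol borinate 24 (not isolated), via boron aldolate 25 (not isolated)
Conditions: 23, (+)-Ipc2BCl (1.3 equiv), Et3N, Et2O, 0 °C; then 21, −78 °C → −20 °C; then 30% H2O2, MeOH, pH 7 buffer, 0 °C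
Reagents that add atoms: none
Why: Paterson boron aldol reaction, in which the diisopinocampheyl enol borinate of the methyl ketone adds 1,2 to the enal through a cyclic transition state under reagent control; (+)-Ipc2BCl should direct attack to the Si face of the aldehyde so that C2′ is formed with the S configuration.

**Step 14**
Reactants: 26 (2′S)-β-hydroxy ketone
Product: 27 (2′S,4′S)-1,3-anti diol
Conditions: Me4NBH(OAc)3, MeCN/AcOH (1:1), −30 °C
Reagents that add atoms: none
Why: Evans–Saksena reduction, in which the C2′ hydroxyl exchanges onto boron and hydride is delivered intramolecularly through a chair transition state; this should give the 1,3-anti diol and set C4′ as S, and the ring holds no ketone that could compete.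

**Step 15**
Reactants: 27 (2′S,4′S)-1,3-anti diol
Product: 28 bis-isobutyrate (2α-OTES; C5′-OTES)
Conditions: i-PrCOCl (4 equiv), pyridine, DMAP (cat.), CH2Cl2, 0 °C → rt
Reagents that add atoms: isobutyryl chloride CC(C)C(Cl)=O
Why: DMAP-catalysed acylation of the two secondary alcohols; the C2 and C5′ oxygens are masked as silyl ethers, so only C2′ and C4′ are esterified and no stereocentre is affected.

**Step 16**
Reactants: 28 bis-isobutyrate
Product: 29 cyclohexenol (2α-OH and C5′-OH free)
Conditions: HF·pyridine, pyridine, THF, 0 °C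
Reagents that add atoms: none
Why: fluoride cleavage of both triethylsilyl ethers under buffered conditions that should leave the acetate and the three isobutyrates in place.

**Step 17**
Reactants: 29 cyclohexenol
Product: 30 CNP0324717.1 (target)
Conditions: VO(acac)2 (5 mol %), t-BuOOH (1.2 equiv, decane), CH2Cl2, 0 °C → rt
Reagents that add atoms: tert-butyl hydroperoxide CC(C)(C)OO
Why: hydroxyl-directed epoxidation, in which the allylic 2α-hydroxyl binds vanadium and delivers the peroxide oxygen to the α face of the C3=C4 alkene; this sets C3 and C4 cis to the hydroxyl and anti to the 5β-acetate, while the homoallylic, ester-flanked C1′ methylene should react much more slowly.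

**Compound list**

1 | 3,3-diethoxypropan-1-ol | CCOC(CCO)OCC | starting material
2 | 3,3-diethoxypropanal | CCOC(CC=O)OCC | intermediate
3 | nitromethane | C[N+](=O)[O-] | starting material
4 | 4,4-diethoxy-1-nitrobutan-2-ol (racemic, not isolated) | CCOC(CC(O)C[N+](=O)[O-])OCC | intermediate
5 | (E)-4,4-diethoxy-1-nitrobut-1-ene | CCOC(C/C=C/[N+](=O)[O-])OCC | intermediate
6 | (tert-butyldimethylsilyloxy)acetaldehyde | O=CCO[Si](C)(C)C(C)(C)C | starting material
7 | (2S,3S)-2-(tert-butyldimethylsilyloxy)-5,5-diethoxy-3-(nitromethyl)pentanal | O=C[C@@H](O[Si](C)(C)C(C)(C)C)[C@@H](CC(OCC)OCC)C[N+](=O)[O-] | intermediate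
8 | 2-nitropropan-1-ol (racemic) | CC(CO)[N+](=O)[O-] | starting material
9 | 2-nitropropene | C=C(C)[N+](=O)[O-] | intermediate
10 | (2S,3S)-2-(tert-butyldimethylsilyloxy)-3-(2,2-diethoxyethyl)-4,6-dinitroheptanal (epimers at the nitro-bearing carbons, not isolated) | O=C[C@@H](O[Si](C)(C)C(C)(C)C)[C@@H](CC(OCC)OCC)C(CC(C)[N+](=O)[O-])[N+](=O)[O-] | intermediate
11 | dinitrocyclohexanol: C1 β-(2,2-diethoxyethyl), C2 β-nitro, C4 β-methyl/α-nitro, C5 α-hydroxy, C6 β-OTBS | CCOC(OCC)C[C@H]1[C@@H]([N+](=O)[O-])C[C@](C)([N+](=O)[O-])[C@H](O)[C@H]1O[Si](C)(C)C(C)(C)C | intermediate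
12 | β-nitro ketone: as 11 with C2 as ketone (not isolated) | CCOC(OCC)C[C@H]1C(=O)C[C@](C)([N+](=O)[O-])[C@H](O)[C@H]1O[Si](C)(C)C(C)(C)C | intermediate
13 | 6β-(2,2-diethoxyethyl)-5β-(tert-butyldimethylsilyloxy)-4α-hydroxy-3-methylcyclohex-2-en-1-one (target numbering: C2 ketone, 5α-OH, 6β-OTBS) | CCOC(OCC)C[C@H]1C(=O)C=C(C)[C@H](O)[C@H]1O[Si](C)(C)C(C)(C)C | intermediate
14 | 5β-acetate of the C5 epimer of 13 (5β-OAc, 6β-OTBS, C2 ketone) | CCOC(OCC)C[C@H]1C(=O)C=C(C)[C@@H](OC(C)=O)[C@H]1O[Si](C)(C)C(C)(C)C | intermediate
15 | 6β-hydroxy-5β-acetoxy enone | CCOC(OCC)C[C@H]1C(=O)C=C(C)[C@@H](OC(C)=O)[C@H]1O | intermediate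
16 | hemiacetal of 15 with isobutyraldehyde at the C6 oxygen (samarium-bound, not isolated) | CCOC(OCC)C[C@H]1C(=O)C=C(C)[C@@H](OC(C)=O)[C@H]1OC(O)C(C)C | intermediate
17 | cyclohexenol: 2α-OH, C3=C4 (4-Me), 5β-OAc, 6β-O-isobutyryl, C1 β-(2,2-diethoxyethyl) | CCOC(OCC)C[C@H]1[C@H](O)C=C(C)[C@@H](OC(C)=O)[C@H]1OC(=O)C(C)C | intermediate
18 | N-(1-ethoxyalkyl)-2,4,6-trimethylpyridinium triflate of the 2α-OTES ether (not isolated) | CCOC(C[C@H]1[C@H](O[Si](CC)(CC)CC)C=C(C)[C@@H](OC(C)=O)[C@H]1OC(=O)C(C)C)[n+]1c(C)cc(C)cc1C.[O-]S(=O)(=O)C(F)(F)F | intermediate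
19 | aldehyde: C1 β-CH2CHO, 2α-OTES, 5β-OAc, 6β-O-isobutyryl | O=CC[C@H]1[C@H](O[Si](CC)(CC)CC)C=C(C)[C@@H](OC(C)=O)[C@H]1OC(=O)C(C)C | intermediate
20 | Mannich base: α-(dimethylaminomethyl) aldehyde (epimers at the new carbon, not isolated) | O=CC(CN(C)C)[C@H]1[C@H](O[Si](CC)(CC)CC)C=C(C)[C@@H](OC(C)=O)[C@H]1OC(=O)C(C)C | intermediate
21 | enal: C1 β-C(=CH2)CHO, 2α-OTES, 5β-OAc, 6β-O-isobutyryl | C=C(C=O)[C@H]1[C@H](O[Si](CC)(CC)CC)C=C(C)[C@@H](OC(C)=O)[C@H]1OC(=O)C(C)C | intermediate
22 | 3-hydroxy-3-methylbutan-2-one | CC(=O)C(C)(C)O | starting material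
23 | 3-methyl-3-(triethylsilyloxy)butan-2-one | CC(=O)C(C)(C)O[Si](CC)(CC)CC | intermediate
24 | diisopinocampheyl enol borinate of 23 (not isolated) | C=C(OB([C@H]1C[C@H]2C[C@@H]([C@@H]1C)C2(C)C)[C@H]1C[C@H]2C[C@@H]([C@@H]1C)C2(C)C)C(C)(C)O[Si](CC)(CC)CC | intermediate
25 | boron aldolate: (2′S)-O-diisopinocampheylboryl adduct (not isolated) | C=C([C@H]1[C@H](O[Si](CC)(CC)CC)C=C(C)[C@@H](OC(C)=O)[C@H]1OC(=O)C(C)C)[C@@H](OB([C@H]1C[C@H]2C[C@@H]([C@@H]1C)C2(C)C)[C@H]1C[C@H]2C[C@@H]([C@@H]1C)C2(C)C)CC(=O)C(C)(C)O[Si](CC)(CC)CC | intermediate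
26 | (2′S)-β-hydroxy ketone (C4′ ketone, C5′-OTES, 2α-OTES) | C=C([C@H]1[C@H](O[Si](CC)(CC)CC)C=C(C)[C@@H](OC(C)=O)[C@H]1OC(=O)C(C)C)[C@@H](O)CC(=O)C(C)(C)O[Si](CC)(CC)CC | intermediate
27 | (2′S,4′S)-1,3-anti diol (C5′-OTES, 2α-OTES) | C=C([C@H]1[C@H](O[Si](CC)(CC)CC)C=C(C)[C@@H](OC(C)=O)[C@H]1OC(=O)C(C)C)[C@@H](O)C[C@H](O)C(C)(C)O[Si](CC)(CC)CC | intermediate
28 | 2′,4′-bis-isobutyrate (C5′-OTES, 2α-OTES) | C=C([C@H]1[C@H](O[Si](CC)(CC)CC)C=C(C)[C@@H](OC(C)=O)[C@H]1OC(=O)C(C)C)[C@H](C[C@H](OC(=O)C(C)C)C(C)(C)O[Si](CC)(CC)CC)OC(=O)C(C)C | intermediate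
29 | 3,4-deoxy target: cyclohex-3-en-2α-ol with 5β-OAc, 6β-O-isobutyryl and the complete side chain | C=C([C@H]1[C@H](O)C=C(C)[C@@H](OC(C)=O)[C@H]1OC(=O)C(C)C)[C@H](C[C@H](OC(=O)C(C)C)C(C)(C)O)OC(=O)C(C)C | intermediate
30 | CNP0324717.1 (3α,4α-epoxide; ring 1S,2S,3S,4S,5S,6S and side chain 2′S,4′S in the numbering used here) | C=C([C@H]1[C@H](O)[C@@H]2O[C@]2(C)[C@@H](OC(C)=O)[C@H]1OC(=O)C(C)C)[C@H](C[C@H](OC(=O)C(C)C)C(C)(C)O)OC(=O)C(C)C | target

**Step count and risks**

Total step count: 17. Longest linear sequence: 15 steps (steps 1–3, 5–11 and 13–17); steps 4 and 12 prepare the two side branches.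

Steps most likely to fail:

Step 5 (key step). What may go wrong: base-induced epimerisation at C6 of the α-silyloxy aldehyde before ring closure, anionic polymerisation of 9, and retro-Henry scrambling of the domino. Fallback: the fallback sets out from 7 and comes back at 11; it decouples the two C–C bond formations by removing the aldehyde during the Michael step. NaBH4 (MeOH, 0 °C) should reduce 7 to (2S,3S)-2-(tert-butyldimethylsilyloxy)-5,5-diethoxy-3-(nitromethyl)pentan-1-ol F1. A weak-base (Et3N or tertiary amine–thiourea) nitro-Michael addition of F1 to 9 should then give the dinitro alcohol F2 with no enolisable aldehyde present. Dess–Martin oxidation returns the acyclic aldehyde 10, which is cyclised in a separate Henry reaction (Et3N, CH2Cl2, −20 °C) to 11.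

Step 7 (Mitsunobu inversion). What may go wrong: slow SN2 displacement at the hindered allylic C5 carbinol (flanked by the C6 silyl ether and the C4 methyl) with competing elimination or ionisation, giving loss of material or incomplete inversion. Fallback: the fallback sets out from 11 and comes back at 14; it sets C5 by hydride delivery instead of displacement. Dess–Martin oxidation of 11 should give the α-nitro ketone F3. NaBH4/CeCl3 (MeOH, −78 °C, acidic quench) should attack anti to the 6β-silyloxy group and give the 5β-alcohol F4, which Ac2O/pyridine converts into the 5β-acetate F5. The conditions of step 6 (NaNO2, AcOH, DMSO; then Et3N) then take F5 directly to 14.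

Step 9 (Evans–Tishchenko reduction). What may go wrong: reductive cleavage of the γ-acetoxy enone by residual divalent samarium, acetyl migration from C5 to C6, or poor intramolecular hydride transfer to the conjugated carbonyl. Fallback: the fallback sets out from 15 and comes back at 17; it replaces intramolecular delivery by reagent control. Isobutyric anhydride/pyridine (0 °C) should acylate the C6 hydroxyl to give the 6β-isobutyryloxy enone F6. A CBS reduction ((S)-2-methyl-CBS-oxazaborolidine, catecholborane, toluene, −78 °C) then delivers hydride to the β face of the C2 carbonyl and gives 17.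

**Further compounds**

F1 | step 5 | (2S,3S)-2-(tert-butyldimethylsilyloxy)-5,5-diethoxy-3-(nitromethyl)pentan-1-ol | OC[C@@H](O[Si](C)(C)C(C)(C)C)[C@@H](CC(OCC)OCC)C[N+](=O)[O-]
F2 | step 5 | (2S,3S)-2-(tert-butyldimethylsilyloxy)-3-(2,2-diethoxyethyl)-4,6-dinitroheptan-1-ol (epimers at the nitro-bearing carbons) | OC[C@@H](O[Si](C)(C)C(C)(C)C)[C@@H](CC(OCC)OCC)C(CC(C)[N+](=O)[O-])[N+](=O)[O-]
F3 | step 7 | α-nitro ketone: 11 with C5 as ketone | CCOC(OCC)C[C@H]1[C@@H]([N+](=O)[O-])C[C@](C)([N+](=O)[O-])C(=O)[C@H]1O[Si](C)(C)C(C)(C)C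
F4 | step 7 | C5 epimer of 11 (5β-OH, cis to 6β-OTBS) | CCOC(OCC)C[C@H]1[C@@H]([N+](=O)[O-])C[C@](C)([N+](=O)[O-])[C@@H](O)[C@H]1O[Si](C)(C)C(C)(C)C
F5 | step 7 | 5β-acetate of F4 | CCOC(OCC)C[C@H]1[C@@H]([N+](=O)[O-])C[C@](C)([N+](=O)[O-])[C@@H](OC(C)=O)[C@H]1O[Si](C)(C)C(C)(C)C
F6 | step 9 | 6β-isobutyryloxy-5β-acetoxy enone (C2 ketone) | CCOC(OCC)C[C@H]1C(=O)C=C(C)[C@@H](OC(C)=O)[C@H]1OC(=O)C(C)C
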